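## Structural features

The target is a 9,9'-epoxylignan: a tetrahydrofuran (ring atoms O, C9, C8, C8', C9') whose two neighbouring ring carbons C8 and C8' each carry one side arm. C8' carries the benzylic methylene C7' of a 4-hydroxy-3-methoxyphenyl (guaiacyl) ring. C8 carries the secondary carbinol C7, which is bonded to a 4-hydroxy-3,5-dimethoxyphenyl (syringyl) ring. The three stereocentres are contiguous: C7 is S, C8 is R and C8' is R. The two ring substituents are trans, and C7-OH and the C8–C8' bond are syn when the chain C9–C8–C7–aryl is drawn as a zigzag. The C7 hydroxyl is benzylic and para to a free phenol, so acid, strong base or hydrogenolysis can ionise it through a quinone methide with loss or inversion of C7; both phenols and both electron-rich rings are also sensitive to oxidants and electrophiles. The real difficulty is that C9 and C9' are plain ether methylenes with no carbonyl handle, while C7/C8 and C8/C8' must both be set. The key step uses the fact that C9' is an unsubstituted O–CH2 bonded to C8', and that C8' is bonded to the benzylic CH2 C7'. Read backwards, the C9'–C8' bond is an oxygen-substituted radical at C9' adding to a C8'=C7' styrene, with the O–C9–C8 tether sized for a five-membered ring.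

## Logic of the disconnections

18 to 17. Three O–Si bonds are cut. Carrying all three hydroxyls as one kind of silyl ether keeps the end game to a single fluoride step and avoids acid, strong base and hydrogenation near the C7 carbinol. The forward step must be buffered so that the phenols stay protonated while the C7 ether is cleaved.

17 to 16. The C9'–C8' bond is cut. This opens the tetrahydrofuran, turns C8'–C7' into an (E)-alkene conjugated to the guaiacyl ring and leaves C9' as an O–CH2–SePh group. The cut is made here because the aryl group makes the alkene a fast radical acceptor and fixes the regiochemistry of addition. The gain is the loss of the ring and of the C8' stereocentre; what remains is an acyclic chain whose only stereocentres, C7 and C8, are an aldol pair. The forward step must close 5-exo faster than the radical is reduced, and must place the new arm trans to the C8 substituent.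

16 to 12 and 15. The O–C9' ether bond is cut, since the C9 oxygen is a primary alkoxide nucleophile and C9' of 15 is an SN2-active α-seleno halide. Acid-based ways of building the O–CH2–Se unit are excluded, because an oxocarbenium ion at C9' would attack the electron-rich styrene. The basic alkylation in turn demands silyl groups that neither migrate to nor are transferred to the alkoxide, which is why triisopropylsilyl is used on all three oxygens. 15 is traced to 13 by cutting the Se–CH2 bond.

12 to 11 to 10. C9 is returned to the acyl oxidation level (C9–N bond to the ring nitrogen of 6) and the C7 O–Si bond is cut. The acyl group at C9 is what allows C7–C8 to be made with control, and it is removed by hydride at no cost in steps. The forward reduction must attack the exocyclic carbonyl only and must not epimerise the doubly activated C8–H.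

10 to 8 and 2. The C7–C8 bond is cut. This is the aldol bond, and making it sets C7 and C8 together from two fragments of similar size. The forward step requires a Z-enolate, reaction at the α-carbon and not the γ-carbon of the dienolate, and facial control by the benzyl group of the auxiliary.

8 to 5 and 6, then 5 to 4. The N–C9 acyl bond is cut first, then the C8'=C7' double bond by a Wittig disconnection to the aldehyde carbon of 4. The olefination must give the (E)-alkene and leave it in conjugation with the arene. 4 and 2 come from 3 and 1 by cutting one O–Si bond each.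

## Other disconnections considered

Alternative 1: The cuts are C7–C8 and C8'–C7', which leave the C9–C8–C8'–C9' core as (5R)-5-(l-menthyloxy)furan-2(5H)-one A1. In the forward step the 2-lithio derivative of 2-[4-(tert-butyldimethylsilyloxy)-3,5-dimethoxyphenyl]-1,3-dithiane A2 would add 1,4 to A1 anti to the menthyloxy group. The lactone enolate would then be alkylated by 4-(bromomethyl)-1-(tert-butyldimethylsilyloxy)-2-methoxybenzene A3 anti to the new C8 substituent, giving the all-trans lactone A4.
- In favour: two C–C bonds, three components and both ring stereocentres in one flask, with acetal-based control from a cheap controller. On convergence and on the security of the C8/C8' trans relationship this plan is the better one.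
- Against: C7 arrives as a dithioacetal. It would have to be unmasked with thiophilic or oxidative reagents (HgCl2 type) next to two electron-rich silyloxyarenes, and then reduced with 7S selectivity that nothing in A4 guarantees. C9 (acetal) and C9' (lactone carbonyl) both sit above the ether oxidation level, so a reduction to the 1,4-diol and a ring closure are needed, and that closure must keep the C7 hydroxyl from forming a competing 7,9'-ether.
- Comparison: both plans use substrate control at C8' (anti alkylation there, chair-like radical closure here), so they are equal in kind. The chosen plan sets C7 with C8 in one aldol and needs no redox correction of the ring carbons. Counting the preparation of A1 to A3 and about six steps after A4, the alternative would be longer overall.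

Alternative 2: The cuts are C8–C9 and C8'–C9', so the whole CH2–O–CH2 unit is removed as a carbonyl ylide. In the forward step CsF would release the parent ylide from chloromethyl (trimethylsilyl)methyl ether A5, and the ylide would add across the (E)-alkene of the enoyl imide A6, bearing an auxiliary of the appropriate handedness, to give the tetrahydrofuran A7.
- In favour: the ring appears at the correct oxidation level with both ring methylenes in one step. A concerted cycloaddition transfers the E geometry to the trans ring relationship with certainty, which is better than the chosen plan on that point.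
- Against: absolute facial control would rest on the oxazolidinone without a chelating Lewis acid, since such acids do not coexist with fluoride, and rotamer freedom of the enoyl imide would erode it. Fluoride would also attack the aryl silyl ether of A6. The CH2 of A6 between arene and alkene is acidic enough for base-induced migration of the double bond into styrene conjugation. C7 and the syringyl ring would still have to be attached afterwards by acyl substitution and ketone reduction, with the C7 configuration governed by C8 alone.
- Comparison: the alternative is stereospecific where the chosen plan is only stereoselective, but it leaves absolute configuration and C7 less secure than an auxiliary-controlled aldol. Step counts would be about equal.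

Alternative 3: The cut is C8–C8'. In the forward step Rh2(PTTL)4 (dirhodium tetrakis[N-phthaloyl-tert-leucinate]) of the enantiomeric series that gives 8'R would decompose the diazo ester A8, and the carbenoid at C8 would insert into one of the two enantiotopic C8'–H bonds to close the γ-lactone A9.
- In favour: the absolute configuration comes from a catalyst and not from a stoichiometric auxiliary. A8 would be assembled by esterification and diazo transfer, so the way to the key step is shorter than in the chosen plan. C8 of A9 lies between two carbonyls, so the trans relationship is under thermodynamic control. On these three points the alternative is the equal or the better.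
- Against: the C8'–H bonds are unactivated methylene C–H bonds β to the ester oxygen. The benzylic C7'–H (six-membered lactone), the electron-rich arenes (aromatic cycloaddition or substitution) and β-lactone formation would compete. A carbenoid flanked by two acceptor groups is very electrophilic, and good enantiocontrol is not assured. After A9 the C7 ketone would need a diastereoselective reduction, and the lactone carbonyl C9 would have to be taken to CH2 through the diol and a selective re-closure.
- Comparison: the alternative wins on atom economy and on the length of the approach to its key step. The chosen plan wins on site selectivity, on the control of C7 and on redox economy after the key step.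

Key step: step 10

Remark on the chemistry: the three hydroxyls are carried as triisopropylsilyl ethers instead of tert-butyldimethylsilyl ethers, because the ether-forming step 9 passes through a primary alkoxide that could take over a less hindered aryl or neighbouring silyl group; the skeletons of 16 and 17 are unaffected. The configurations were checked: the syn aldol with the (S)-auxiliary gives 7S,8R, and the trans closure gives 8'R, as the target requires.

## Route

Step 1
Reactants: 1 syringaldehyde (4-hydroxy-3,5-dimethoxybenzaldehyde)
Product: 2 3,5-dimethoxy-4-(triisopropylsilyloxy)benzaldehyde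
Conditions: TIPSCl, imidazole, DMF, rt to 40 °C
Reagents that add atoms: triisopropylsilyl chloride, CC(C)[Si](Cl)(C(C)C)C(C)C
Why: Imidazole-promoted silylation of the phenol masks the acidic OH for the later enolate, hydride and alkoxide steps; the bulky triisopropylsilyl aryl ether is chosen for its resistance to alkoxides.

Step 2
Reactants: 3 vanillin (4-hydroxy-3-methoxybenzaldehyde)
Product: 4 3-methoxy-4-(triisopropylsilyloxy)benzaldehyde
Conditions: TIPSCl, imidazole, DMF, rt
Reagents that add atoms: triisopropylsilyl chloride, CC(C)[Si](Cl)(C(C)C)C(C)C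
Why: Same phenol silylation as in step 1; the silyl ether must survive the basic Wittig, hydride and alkoxide steps that follow.

Step 3
Reactants: 4 3-methoxy-4-(triisopropylsilyloxy)benzaldehyde
Product: 5 (E)-4-[3-methoxy-4-(triisopropylsilyloxy)phenyl]but-3-enoic acid
Conditions: Ph3P+CH2CH2CO2H Br−, NaHMDS (2 equiv per salt), THF, −78 °C to rt; then 1 M HCl to pH 3
Reagents that add atoms: (2-carboxyethyl)triphenylphosphonium bromide, [Br-].OC(=O)CC[P+](c1ccccc1)(c1ccccc1)c1ccccc1
Why: Wittig reaction of the ylide–carboxylate; ylides that carry an anionic carboxylate are expected to give mainly the (E)-alkene with aromatic aldehydes, and the double bond should stay conjugated to the arene and not to the carboxyl group.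

Step 4
Reactants: 5 (E)-4-[3-methoxy-4-(triisopropylsilyloxy)phenyl]but-3-enoic acid; 6 (S)-4-benzyl-2-oxazolidinone
Product: 8 (S)-4-benzyl-3-{(E)-4-[3-methoxy-4-(triisopropylsilyloxy)phenyl]but-3-enoyl}oxazolidin-2-one, via mixed pivalic anhydride 7 (not isolated)
Conditions: PivCl, Et3N, THF, −20 °C; then 6, LiCl, rt
Reagents that add atoms: none
Why: N-acylation of the oxazolidinone through a mixed anhydride with LiCl/Et3N activation; attack should occur at the less hindered acyl carbon, and the styrene-conjugated β,γ-alkene is the more stable isomer and should not migrate.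

Step 5
Reactants: 8 (S)-4-benzyl-3-{(E)-4-[3-methoxy-4-(triisopropylsilyloxy)phenyl]but-3-enoyl}oxazolidin-2-one; 2 3,5-dimethoxy-4-(triisopropylsilyloxy)benzaldehyde
Product: 10 (S)-4-benzyl-3-{(2S,3E)-2-[(S)-[3,5-dimethoxy-4-(triisopropylsilyloxy)phenyl](hydroxy)methyl]-4-[3-methoxy-4-(triisopropylsilyloxy)phenyl]but-3-enoyl}oxazolidin-2-one, via dibutylboron Z-enolate 9 (not isolated)
Conditions: Bu2BOTf, iPr2NEt, CH2Cl2, −78 to 0 °C; then 2, −78 to 0 °C; pH 7 buffer, MeOH, 30% H2O2, 0 °C
Reagents that add atoms: none
Why: Evans syn aldol: the Z-configured boron dienolate should react at its α-carbon through a closed chair transition state with the oxazolidinone carbonyl turned away from the enolate oxygen, so the aldehyde approaches the face opposite the benzyl group; this sets C8 (2S in the imide) and C7 (S) as the syn pair of the target.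

Step 6
Reactants: 10 (S)-4-benzyl-3-{(2S,3E)-2-[(S)-[3,5-dimethoxy-4-(triisopropylsilyloxy)phenyl](hydroxy)methyl]-4-[3-methoxy-4-(triisopropylsilyloxy)phenyl]but-3-enoyl}oxazolidin-2-one
Product: 11 (S)-4-benzyl-3-{(2S,3E)-2-[(S)-[3,5-dimethoxy-4-(triisopropylsilyloxy)phenyl](triisopropylsilyloxy)methyl]-4-[3-methoxy-4-(triisopropylsilyloxy)phenyl]but-3-enoyl}oxazolidin-2-one
Conditions: TIPSOTf, 2,6-lutidine, CH2Cl2, 0 °C to rt
Reagents that add atoms: triisopropylsilyl trifluoromethanesulfonate, CC(C)[Si](OS(=O)(=O)C(F)(F)F)(C(C)C)C(C)C
Why: Silyl triflate with a hindered pyridine base should silylate the benzylic aldol hydroxyl without retro-aldol cleavage or epimerisation at the acidic C8–H; the ether blocks the C7 oxygen for step 9 and enlarges the C8 substituent for step 10.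

Step 7
Reactants: 11 (S)-4-benzyl-3-{(2S,3E)-2-[(S)-[3,5-dimethoxy-4-(triisopropylsilyloxy)phenyl](triisopropylsilyloxy)methyl]-4-[3-methoxy-4-(triisopropylsilyloxy)phenyl]but-3-enoyl}oxazolidin-2-one
Product: 12 (2R,3E)-2-{(S)-[3,5-dimethoxy-4-(triisopropylsilyloxy)phenyl](triisopropylsilyloxy)methyl}-4-[3-methoxy-4-(triisopropylsilyloxy)phenyl]but-3-en-1-ol
Conditions: LiBH4, MeOH (1 equiv), THF, 0 °C; sat. aq. NH4Cl
Reagents that add atoms: none
Why: Reductive removal of the auxiliary: hydride should attack the exocyclic imide carbonyl and take C9 to CH2OH at 0 °C without touching a stereocentre; the C8 descriptor changes from S to R only because the substituent priorities change.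

Step 8
Reactants: 13 diphenyl diselenide
Product: 15 chloromethyl phenyl selenide, via sodium benzeneselenolate 14 (not isolated)
Conditions: NaBH4, EtOH, 0 °C; then added slowly to BrCH2Cl (large excess), 0 °C to rt
Reagents that add atoms: bromochloromethane, ClCBr
Why: Borohydride cleaves the Se–Se bond and the selenolate displaces bromide from the dihalomethane in an SN2 reaction; inverse addition into excess dihalide should limit a second substitution on the product.

Step 9
Reactants: 12 (2R,3E)-2-{(S)-[3,5-dimethoxy-4-(triisopropylsilyloxy)phenyl](triisopropylsilyloxy)methyl}-4-[3-methoxy-4-(triisopropylsilyloxy)phenyl]but-3-en-1-ol; 15 chloromethyl phenyl selenide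
Product: 16 {[(2R,3E)-2-{(S)-[3,5-dimethoxy-4-(triisopropylsilyloxy)phenyl](triisopropylsilyloxy)methyl}-4-[3-methoxy-4-(triisopropylsilyloxy)phenyl]but-3-en-1-yl]oxymethyl}(phenyl)selane (the phenylselenomethyl ether of 12)
Conditions: NaH, THF, 0 °C; then 15, Bu4NI (cat.), 0 °C to rt
Reagents that add atoms: none
Why: Williamson etherification of the primary alkoxide with the α-seleno chloride, helped by iodide exchange; base is used because acid-promoted acetal formation would send an oxocarbenium ion onto the electron-rich styrene, and the hindered triisopropylsilyl ethers are not expected to migrate or transfer to the alkoxide.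

Step 10
Reactants: 16 the phenylselenomethyl ether of 12
Product: 17 (3R,4R)-3-{(S)-[3,5-dimethoxy-4-(triisopropylsilyloxy)phenyl](triisopropylsilyloxy)methyl}-4-[3-methoxy-4-(triisopropylsilyloxy)benzyl]tetrahydrofuran
Conditions: Bu3SnH (syringe pump), AIBN (cat.), benzene (0.01 M), 80 °C
Reagents that add atoms: none
Why: Radical chain reaction: the Bu3Sn radical, started by AIBN, takes the PhSe group from C9' of 16, the weak C–Se bond next to oxygen making this abstraction fast, and leaves an alkoxymethyl radical. This radical adds to C8' of the (E)-styrene in a 5-exo-trig closure that forms the C9'–C8' bond and the tetrahydrofuran (ring atoms C9', O, C9, C8, C8'), and the benzylic radical at C7' then takes hydrogen from Bu3SnH and regenerates the chain carrier. The closest known reaction type is the Bu3SnH-mediated cyclisation of alkoxymethyl radicals from phenylselenomethyl ethers of homoallylic alcohols to 3,4-disubstituted tetrahydrofurans. The only new stereocentre, C8', is controlled by C8: in the chair-like transition state the large aryl(silyloxy)methyl group on C8 lies pseudo-equatorial, so the arylmethyl arm should end trans to it (8'R). The step needs cyclisation to outrun direct reduction of the first radical, which the aryl-activated alkene and a low stationary Bu3SnH concentration (slow addition, high dilution) should secure. It needs exo and not endo closure, which is secured because attack at C7' would give an unstabilised secondary radical in a six-membered ring while attack at C8' gives a benzylic one. A 1,5-hydrogen shift from C7–H is the remaining competitor, and it is disfavoured by the nucleophilic character of both partners and by the bulky silyl ether on C7. C7 and C8 carry no radical or ionic character at any point and should keep their configuration.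

Step 11
Reactants: 17 (3R,4R)-3-{(S)-[3,5-dimethoxy-4-(triisopropylsilyloxy)phenyl](triisopropylsilyloxy)methyl}-4-[3-methoxy-4-(triisopropylsilyloxy)benzyl]tetrahydrofuran
Product: 18 (S)-(4-hydroxy-3,5-dimethoxyphenyl)[(3R,4R)-4-(4-hydroxy-3-methoxybenzyl)tetrahydrofuran-3-yl]methanol (CNP0307127.1)
Conditions: TBAF, AcOH (1:1), THF, 0 °C to rt
Reagents that add atoms: none
Why: Fluoride cleaves all three Si–O bonds; the acetic acid buffer keeps the phenols protonated so that the C7 carbinol, benzylic and para to a phenol, is not ionised through a quinone methide, and no stereocentre is affected.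

## Compound list

1 | syringaldehyde | COc1cc(C=O)cc(OC)c1O | starting material
2 | 3,5-dimethoxy-4-(triisopropylsilyloxy)benzaldehyde | COc1cc(C=O)cc(OC)c1O[Si](C(C)C)(C(C)C)C(C)C | intermediate
3 | vanillin | COc1cc(C=O)ccc1O | starting material
4 | 3-methoxy-4-(triisopropylsilyloxy)benzaldehyde | COc1cc(C=O)ccc1O[Si](C(C)C)(C(C)C)C(C)C | intermediate
5 | (E)-4-[3-methoxy-4-(triisopropylsilyloxy)phenyl]but-3-enoic acid | COc1cc(/C=C/CC(=O)O)ccc1O[Si](C(C)C)(C(C)C)C(C)C | intermediate
6 | (S)-4-benzyl-2-oxazolidinone | O=C1N[C@@H](Cc2ccccc2)CO1 | starting material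
7 | (E)-4-[3-methoxy-4-(triisopropylsilyloxy)phenyl]but-3-enoic pivalic anhydride (formed in the flask, not isolated) | COc1cc(/C=C/CC(=O)OC(=O)C(C)(C)C)ccc1O[Si](C(C)C)(C(C)C)C(C)C | intermediate
8 | (S)-4-benzyl-3-{(E)-4-[3-methoxy-4-(triisopropylsilyloxy)phenyl]but-3-enoyl}oxazolidin-2-one | COc1cc(/C=C/CC(=O)N2[C@@H](Cc3ccccc3)COC2=O)ccc1O[Si](C(C)C)(C(C)C)C(C)C | intermediate
9 | dibutylboron (Z)-enolate of 8 (formed in the flask, not isolated) | CCCCB(CCCC)O/C(=C\C=C\c1ccc(O[Si](C(C)C)(C(C)C)C(C)C)c(OC)c1)N1[C@@H](Cc2ccccc2)COC1=O | intermediate
10 | (S)-4-benzyl-3-{(2S,3E)-2-[(S)-[3,5-dimethoxy-4-(triisopropylsilyloxy)phenyl](hydroxy)methyl]-4-[3-methoxy-4-(triisopropylsilyloxy)phenyl]but-3-enoyl}oxazolidin-2-one | COc1cc(/C=C/[C@H](C(=O)N2[C@@H](Cc3ccccc3)COC2=O)[C@H](O)c2cc(OC)c(O[Si](C(C)C)(C(C)C)C(C)C)c(OC)c2)ccc1O[Si](C(C)C)(C(C)C)C(C)C | intermediate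
11 | (S)-4-benzyl-3-{(2S,3E)-2-[(S)-[3,5-dimethoxy-4-(triisopropylsilyloxy)phenyl](triisopropylsilyloxy)methyl]-4-[3-methoxy-4-(triisopropylsilyloxy)phenyl]but-3-enoyl}oxazolidin-2-one | COc1cc(/C=C/[C@H](C(=O)N2[C@@H](Cc3ccccc3)COC2=O)[C@H](O[Si](C(C)C)(C(C)C)C(C)C)c2cc(OC)c(O[Si](C(C)C)(C(C)C)C(C)C)c(OC)c2)ccc1O[Si](C(C)C)(C(C)C)C(C)C | intermediate
12 | (2R,3E)-2-{(S)-[3,5-dimethoxy-4-(triisopropylsilyloxy)phenyl](triisopropylsilyloxy)methyl}-4-[3-methoxy-4-(triisopropylsilyloxy)phenyl]but-3-en-1-ol | COc1cc(/C=C/[C@H](CO)[C@H](O[Si](C(C)C)(C(C)C)C(C)C)c2cc(OC)c(O[Si](C(C)C)(C(C)C)C(C)C)c(OC)c2)ccc1O[Si](C(C)C)(C(C)C)C(C)C | intermediate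
13 | diphenyl diselenide | c1ccc(cc1)[Se][Se]c1ccccc1 | starting material
14 | sodium benzeneselenolate (formed in the flask, not isolated) | [Na+].[Se-]c1ccccc1 | intermediate
15 | chloromethyl phenyl selenide | ClC[Se]c1ccccc1 | intermediate
16 | phenylselenomethyl ether of 12, (7S,8R) in lignan numbering | COc1cc(/C=C/[C@H](COC[Se]c2ccccc2)[C@H](O[Si](C(C)C)(C(C)C)C(C)C)c2cc(OC)c(O[Si](C(C)C)(C(C)C)C(C)C)c(OC)c2)ccc1O[Si](C(C)C)(C(C)C)C(C)C | intermediate
17 | (3R,4R)-3-{(S)-[3,5-dimethoxy-4-(triisopropylsilyloxy)phenyl](triisopropylsilyloxy)methyl}-4-[3-methoxy-4-(triisopropylsilyloxy)benzyl]tetrahydrofuran | COc1cc(C[C@H]2COC[C@@H]2[C@H](O[Si](C(C)C)(C(C)C)C(C)C)c2cc(OC)c(O[Si](C(C)C)(C(C)C)C(C)C)c(OC)c2)ccc1O[Si](C(C)C)(C(C)C)C(C)C | intermediate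
18 | (S)-(4-hydroxy-3,5-dimethoxyphenyl)[(3R,4R)-4-(4-hydroxy-3-methoxybenzyl)tetrahydrofuran-3-yl]methanol (CNP0307127.1) | COc1cc(C[C@H]2COC[C@@H]2[C@H](O)c2cc(OC)c(O)c(OC)c2)ccc1O | target

## Step count and least certain steps

Total: 11 steps. Longest linear sequence: 9 steps (3 to 18 through steps 2, 3, 4, 5, 6, 7, 9, 10 and 11).

**Step 10 (key step).** The most likely failures are hydrogen transfer to the alkoxymethyl radical before ring closure, erosion of the trans preference at 80 °C, and an inefficient chain because the stabilised benzylic radical abstracts hydrogen slowly. The fallback replaces the radical by an anionic closure of the same bond. It sets out from 12, which would be alkylated (KH, Bu3SnCH2I, THF) to the tributylstannylmethyl ether of 12 F1. Tin–lithium exchange with BuLi in THF at −78 °C would give an α-alkoxymethyllithium that closes 5-exo onto the styrene on warming towards 0 °C, and the benzyllithium would be quenched with MeOH. This intramolecular carbolithiation is a known reaction type for tetrahydrofurans, and it returns to the route at 17.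

**Step 9.** The most likely failure is movement of a silyl group to the primary alkoxide, by 1,3-migration from the C7 oxygen or by transfer from an aryl oxygen, which would scramble the position of the ether. The fallback avoids an alkoxide next to a C7 silyl ether. It sets out from 10, which would be reduced (LiBH4, MeOH, THF, 0 °C) to (1S,2R,3E)-1-[3,5-dimethoxy-4-(triisopropylsilyloxy)phenyl]-2-(hydroxymethyl)-4-[3-methoxy-4-(triisopropylsilyloxy)phenyl]but-3-en-1-ol F2. Bu2SnO in toluene at reflux would convert F2 to the dibutylstannylene acetal of F2 F3, which 15 and Bu4NI should alkylate at the primary oxygen to give the C7-hydroxy phenylselenomethyl ether F4. Silylation of F4 (TIPSOTf, 2,6-lutidine) returns to the route at 16.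

**Step 5.** The most likely failures are slow addition of the boron dienolate to the electron-rich, deactivated aldehyde, competing reaction at the γ-carbon, and retro-aldol cleavage on work-up. The fallback uses a more reactive TiCl4-derived enolate of a thiazolidinethione. It sets out from 5, which would be coupled with (S)-4-benzylthiazolidine-2-thione (EDC, DMAP) to the N-acyl thiazolidinethione F5. Enolisation with TiCl4, iPr2NEt and N-methylpyrrolidinone and addition of 2 should give the syn aldol adduct of the same sense F6. Silylation (TIPSOTf, 2,6-lutidine) would give the silyl ether F7, and NaBH4 in THF/EtOH would remove the auxiliary under milder hydride conditions and return to the route at 12.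

**Step 3.** The most likely failures are incomplete E-selectivity with a difficult separation, and attack of the strongly basic ylide medium on the aryl silyl ether. The fallback builds the acid by condensation instead of olefination. It sets out from 4, which would be homologated with Ph3P=CHOMe to the enol ether 4-(2-methoxyvinyl)-2-methoxy-1-(triisopropylsilyloxy)benzene F8. Mild acid hydrolysis would give 2-[3-methoxy-4-(triisopropylsilyloxy)phenyl]acetaldehyde F9. A Knoevenagel–Doebner condensation of F9 with malonic acid under decarboxylative, β,γ-selective conditions (piperidinium acetate, DMSO, 100 °C) should place the double bond in conjugation with the arene with E geometry, and returns to the route at 5.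

Further compounds

F1 | step 10 | tributylstannylmethyl ether of 12 | COc1cc(/C=C/[C@H](COC[Sn](CCCC)(CCCC)CCCC)[C@H](O[Si](C(C)C)(C(C)C)C(C)C)c2cc(OC)c(O[Si](C(C)C)(C(C)C)C(C)C)c(OC)c2)ccc1O[Si](C(C)C)(C(C)C)C(C)C
F2 | step 9 | (1S,2R,3E)-1-[3,5-dimethoxy-4-(triisopropylsilyloxy)phenyl]-2-(hydroxymethyl)-4-[3-methoxy-4-(triisopropylsilyloxy)phenyl]but-3-en-1-ol | COc1cc(/C=C/[C@H](CO)[C@H](O)c2cc(OC)c(O[Si](C(C)C)(C(C)C)C(C)C)c(OC)c2)ccc1O[Si](C(C)C)(C(C)C)C(C)C
F3 | step 9 | dibutylstannylene acetal of F2 (2,2-dibutyl-1,3,2-dioxastanninane) | CCCC[Sn]1(CCCC)OC[C@@H](/C=C/c2ccc(O[Si](C(C)C)(C(C)C)C(C)C)c(OC)c2)[C@@H](c2cc(OC)c(O[Si](C(C)C)(C(C)C)C(C)C)c(OC)c2)O1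
F4 | step 9 | C7-hydroxy phenylselenomethyl ether, (1S,2R,3E)-1-[3,5-dimethoxy-4-(triisopropylsilyloxy)phenyl]-4-[3-methoxy-4-(triisopropylsilyloxy)phenyl]-2-[(phenylselanylmethoxy)methyl]but-3-en-1-ol | COc1cc(/C=C/[C@H](COC[Se]c2ccccc2)[C@H](O)c2cc(OC)c(O[Si](C(C)C)(C(C)C)C(C)C)c(OC)c2)ccc1O[Si](C(C)C)(C(C)C)C(C)C
F5 | step 5 | (E)-1-[(S)-4-benzyl-2-thioxothiazolidin-3-yl]-4-[3-methoxy-4-(triisopropylsilyloxy)phenyl]but-3-en-1-one | COc1cc(/C=C/CC(=O)N2[C@@H](Cc3ccccc3)CSC2=S)ccc1O[Si](C(C)C)(C(C)C)C(C)C
F6 | step 5 | (2S,3E)-1-[(S)-4-benzyl-2-thioxothiazolidin-3-yl]-2-[(S)-[3,5-dimethoxy-4-(triisopropylsilyloxy)phenyl](hydroxy)methyl]-4-[3-methoxy-4-(triisopropylsilyloxy)phenyl]but-3-en-1-one | COc1cc(/C=C/[C@H](C(=O)N2[C@@H](Cc3ccccc3)CSC2=S)[C@H](O)c2cc(OC)c(O[Si](C(C)C)(C(C)C)C(C)C)c(OC)c2)ccc1O[Si](C(C)C)(C(C)C)C(C)C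
F7 | step 5 | (2S,3E)-1-[(S)-4-benzyl-2-thioxothiazolidin-3-yl]-2-[(S)-[3,5-dimethoxy-4-(triisopropylsilyloxy)phenyl](triisopropylsilyloxy)methyl]-4-[3-methoxy-4-(triisopropylsilyloxy)phenyl]but-3-en-1-one | COc1cc(/C=C/[C@H](C(=O)N2[C@@H](Cc3ccccc3)CSC2=S)[C@H](O[Si](C(C)C)(C(C)C)C(C)C)c2cc(OC)c(O[Si](C(C)C)(C(C)C)C(C)C)c(OC)c2)ccc1O[Si](C(C)C)(C(C)C)C(C)C
F8 | step 3 | 4-(2-methoxyvinyl)-2-methoxy-1-(triisopropylsilyloxy)benzene (E/Z mixture, geometry not defined) | COC=Cc1ccc(O[Si](C(C)C)(C(C)C)C(C)C)c(OC)c1
F9 | step 3 | 2-[3-methoxy-4-(triisopropylsilyloxy)phenyl]acetaldehyde | COc1cc(CC=O)ccc1O[Si](C(C)C)(C(C)C)C(C)C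
A1 | alternative 1 | (5R)-5-[(1R,2S,5R)-menthyloxy]furan-2(5H)-one | O=C1O[C@@H](O[C@H]2[C@H](C(C)C)CC[C@@H](C)C2)C=C1
A2 | alternative 1 | 2-[4-(tert-butyldimethylsilyloxy)-3,5-dimethoxyphenyl]-1,3-dithiane | COc1cc(C2SCCCS2)cc(OC)c1O[Si](C)(C)C(C)(C)C
A3 | alternative 1 | 4-(bromomethyl)-1-(tert-butyldimethylsilyloxy)-2-methoxybenzene | COc1cc(CBr)ccc1O[Si](C)(C)C(C)(C)C
A4 | alternative 1 | (3R,4R,5R)-3-[4-(tert-butyldimethylsilyloxy)-3-methoxybenzyl]-4-{2-[4-(tert-butyldimethylsilyloxy)-3,5-dimethoxyphenyl]-1,3-dithian-2-yl}-5-[(1R,2S,5R)-menthyloxy]dihydrofuran-2(3H)-one | O=C1O[C@@H](O[C@H]2[C@H](C(C)C)CC[C@@H](C)C2)[C@H](C2(SCCCS2)c2cc(OC)c(O[Si](C)(C)C(C)(C)C)c(OC)c2)[C@H]1Cc1ccc(O[Si](C)(C)C(C)(C)C)c(OC)c1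
A5 | alternative 2 | chloromethyl (trimethylsilyl)methyl ether | C[Si](C)(C)COCCl
A6 | alternative 2 | 4-benzyl-3-{(E)-4-[4-(tert-butyldimethylsilyloxy)-3-methoxyphenyl]but-2-enoyl}oxazolidin-2-one (auxiliary stereochemistry not shown here or in A7) | O=C1OCC(Cc2ccccc2)N1C(=O)/C=C/Cc1ccc(O[Si](C)(C)C(C)(C)C)c(OC)c1
A7 | alternative 2 | 4-benzyl-3-{[(3R,4R)-4-(4-tert-butyldimethylsilyloxy-3-methoxybenzyl)tetrahydrofuran-3-yl]carbonyl}oxazolidin-2-one | O=C1OCC(Cc2ccccc2)N1C(=O)[C@H]1COC[C@@H]1Cc1ccc(O[Si](C)(C)C(C)(C)C)c(OC)c1
A8 | alternative 3 | 3-[4-(tert-butyldimethylsilyloxy)-3-methoxyphenyl]propyl 3-[4-(tert-butyldimethylsilyloxy)-3,5-dimethoxyphenyl]-2-diazo-3-oxopropanoate | [N-]=[N+]=C(C(=O)OCCCc1ccc(O[Si](C)(C)C(C)(C)C)c(OC)c1)C(=O)c1cc(OC)c(O[Si](C)(C)C(C)(C)C)c(OC)c1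
A9 | alternative 3 | (3S,4R)-3-[4-(tert-butyldimethylsilyloxy)-3,5-dimethoxybenzoyl]-4-[4-(tert-butyldimethylsilyloxy)-3-methoxybenzyl]dihydrofuran-2(3H)-one | O=C1OC[C@H](Cc2ccc(O[Si](C)(C)C(C)(C)C)c(OC)c2)[C@H]1C(=O)c1cc(OC)c(O[Si](C)(C)C(C)(C)C)c(OC)c1
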